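The examiner puts the runs and four set-ups on the bench.

| setting | Monday's | Thursday's | Sunday's | oak | elm | cedar | larch |
|---|---|---|---|---|---|---|---|
| substrate | 2 M | 2.8 M | 2 M | 2.0 M | 2.0 M | 2.0 M | 2.0 M |
| partner | 1.2 M | 1.2 M | 1.2 M | 1.20 M | 1.20 M | 1.20 M | 1.20 M |
| free catalyst | 100 mM | 100 mM | 200 mM | 100 mM | 100 mM | 100 mM | 100 mM |
| remark | run made earlier | run made earlier | run made earlier | one stirred flow tank at steady state, fed with the mixture as stated, mean residence time 10.0 min | a tube with plug flow, the mixed feed as stated, residence time 2.0 min | a single well-mixed tank run continuously and read at steady state, 2.0 min in it on average | a closed flask charged with all of it at once and left for 2.0 min |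
| time |  |  |  |  | 2.0 min |  | 2.0 min |

Monday's run (percent of the substrate charged)

| time / s | target / % | substrate / % |
|---|---|---|
| 10.0 | 0.1 | 96.1 |
| 25.0 | 1.9 | 94.6 |
| 50.0 | 4.9 | 90.8 |
| 80.0 | 9.0 | 87.3 |

Thursday's run (percent of the substrate charged)

| time / min | target / % | substrate / % |
|---|---|---|
| 0.667 | 4.0 | 93.7 |
| 1.33 | 7.1 | 90.0 |
| 2.00 | 10.2 | 86.6 |
| 2.50 | 12.9 | 84.3 |

Sunday's run (percent of the substrate charged)

| time / min | target / % | substrate / % |
|---|---|---|
| 0.333 | 3.0 | 89.8 |
| 0.833 | 10.5 | 82.6 |
| 1.50 | 19.5 | 74.3 |
| 2.50 | 29.7 | 63.6 |

(each reading ± 0.3 percentage points)

- the set-up with the highest amount of target at the outlet or at the end, in percent of the substrate put in ("none" if the first two lie within 2 percentage points) (oak / elm / cedar / larch / none)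
- amount of target at the outlet or at the end, in percent of the substrate put in, oak
- amount of target at the outlet or at the end, in percent of the substrate put in, elm
- amount of target at the outlet or at the end, in percent of the substrate put in, cedar
- amount of target at the outlet or at the end, in percent of the substrate put in, larch

- the stated concentrations are those of everything mixed, before any reaction; amounts are the same in each set-up
- steps that have been proposed: substrate + free catalyst <-> catalyst intermediate A; partner + catalyst intermediate A -> catalyst intermediate B; catalyst intermediate B -> by-product + catalyst intermediate C; catalyst intermediate C <-> catalyst intermediate D; catalyst intermediate D -> free catalyst + target; partner -> decomposed reagent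
- the earlier runs were made in a closed, stirred flask

"What pace do you read from Monday's run?" Between 50.0 s and 80.0 s target rises from 4.9% to 9.0%, which is 2.73 mM s⁻¹.

"What moves that pace?" Thursday's run, with more substrate, reads 2.52 mM s⁻¹ late on, no gain. Sunday's run, with twice the catalyst, reads 5.00 mM s⁻¹ early on. So I take the pace to follow the catalyst.

"And what ends it?" The partner is the limiting reagent: one is spent per target, and its charge caps target at 60.0% of the substrate. I divide the partner charge by the pace and call this the partner time, 7.32 min, the time the charge would last at Monday's pace. For this charge, a stay shorter than the partner time leaves control with the catalyst, and a longer one hands it to the partner.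

"Where do the flasks stand?" Larch and elm share one history, and 2.0 min is shorter than the partner time. Running Monday's pace on from its last reading gives 14.5%.

"But suppose the pace falls as partner goes, and a tank sits at its outlet level. What then?" If the pace falls in step with the partner, a tank gives the cap times stay over stay plus partner time. That is my assumption, and it ignores the partner's decomposition. By that reckoning cedar gets 12.9%. Oak, whose 10.0 min is longer than the partner time, gets 34.6%, so I commit to oak.

The forecast names oak, with 14% for elm, 12.7% for cedar, 14% for larch and 35% for oak, close to my figures but not the same, the one for oak from "balancing rate against partner consumption over 600 s".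

The best set-up is oak: oak gives 32.5%, elm 13.5%, cedar 12.2% and larch 13.5%.

    substrate + free catalyst ⇌ catalyst intermediate A (K = 0.640 M⁻¹, k = 0.120 M⁻¹ s⁻¹)
    partner + catalyst intermediate A → catalyst intermediate B (k = 0.190 M⁻¹ s⁻¹)
    catalyst intermediate B → by-product + catalyst intermediate C (k = 0.0420 s⁻¹)
    catalyst intermediate C ⇌ catalyst intermediate D (K = 0.660, k = 13.0 s⁻¹)
    catalyst intermediate D → free catalyst + target (k = 2.70 s⁻¹)
    partner → decomposed reagent (k = 0.00270 s⁻¹)

In oak, the half-life of partner by decomposition alone is 4.3 min, shorter than the partner time of 7.32 min, and the mixture stays 10.0 min on average, with 32.5% of target at the outlet, 54.2% of the 60.0% that the partner charge allows. In larch, the second flask, the 2.0 min is shorter than both that half-life and the partner time, and at the end the flask holds 13.5% of target with 82.9% of the substrate charged still there.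

Readings and results were computed for substances that don't exist; scatter was added.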